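All runs stem from a simulated flask for an exercise, and the scatter is random.

1. Late in the earlier birch run, at 6.00 min, I read single product 15.1% and double product 36.1%, so the share of single product in the two is down to 29.5%.

| flask | substrate | partner | temperature | remark | time |
|---|---|---|---|---|---|
| ash | 10 mM | 1.5 equiv | 25 °C | run made earlier |  |
| birch | 14 mM | 1.5 equiv | 40 °C | run made earlier |  |
| larch | 22 mM | 1.5 equiv | 25 °C | run made earlier |  |
| grey | 10 mM | 1.50 equiv (fed, over 4.0 min) | 40 °C | all else is in the flask from the start; the feed brings no volume worth counting | 6.0 min |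
| red | 10 mM | 1.50 equiv | 40 °C | everything together at the start | 6.0 min |
| green | 10 mM | 1.50 equiv (fed, over 4.0 min) |  | the addition at 0 °C, then warmed to 40 °C; the feed brings no volume worth counting | 6.0 min |
| teal | 10 mM (fed, over 4.0 min) | 1.50 equiv | 40 °C | all else is in the flask from the start; the feed brings no volume worth counting | 6.0 min |

| run | time / min | single product / % | double product / % | substrate / % |
|---|---|---|---|---|
| ash | 1.00 | 27.4 | 1.8 | 67.8 |
| ash | 1.33 | 29.2 | 2.2 | 62.6 |
| ash | 2.00 | 32.7 | 3.5 | 57.9 |
| ash | 3.00 | 32.2 | 3.6 | 51.0 |
| ash | 5.00 | 31.4 | 10.1 | 49.4 |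
| ash | 8.00 | 24.1 | 16.7 | 47.2 |
| ash | 12.0 | 17.1 | 24.5 | 47.1 |
| birch | 0.500 | 39.4 | 3.2 | 51.4 |
| birch | 0.667 | 42.3 | 3.8 | 46.7 |
| birch | 1.00 | 46.6 | 6.6 | 41.6 |
| birch | 1.50 | 38.3 | 11.3 | 39.7 |
| birch | 2.50 | 30.3 | 17.5 | 38.1 |
| birch | 4.00 | 24.5 | 26.7 | 37.7 |
| birch | 6.00 | 15.1 | 36.1 | 35.7 |
| larch | 2.00 | 31.5 | 8.4 | 50.6 |
| larch | 3.00 | 25.5 | 13.9 | 50.4 |
| larch | 5.00 | 18.0 | 21.5 | 48.7 |
| larch | 6.00 | 15.1 | 27.2 | 46.7 |
| larch | 8.00 | 9.0 | 33.0 | 42.3 |
| larch | 10.0 | 6.5 | 39.2 | 39.1 |
| larch | 12.0 | 5.6 | 44.9 | 36.5 |

(standard deviation of a reading: 1 percentage point)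

1. the flask that comes out highest in share of single product in single product plus double product, or "all alike" when all lie within 1.5 percentage points (grey / red / green / teal / all alike)
2. share of single product in single product plus double product at the end, grey
3. share of single product in single product plus double product at the end, red
4. share of single product in single product plus double product at the end, green
5. share of single product in single product plus double product at the end, teal

- the earlier runs were read with a standard deviation of 1 percentage point

2. I take partner to turn single product into double product, so I treat the share as decaying pseudo-first-order at a given c(partner). I count each substrate lost as one partner used and each double product as one more. Birch has then used 100% of its substrate charge in partner.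

3. A straight line from charge to end stands in for the curve of c(partner), giving birch a mean of 14.0 mM. Mean c(partner) times time is the exposure, and 47.6 mM·min, read from birch at 40 °C, is the half-exposure, the exposure that halves the share at that temperature.

4. My reckoning for red assumes the same fraction used as birch, so mean c(partner) is 9.98 mM, exposure is 59.9 mM·min, and the share is 41.8%.

5. For green I assume the cold addition counts as nil and keep red's mean c(partner), leaving 2.00 min warm and a share of 74.8%. Keep green cold until its feed ends, since the warm minutes are what I count. I make no reckoning for grey or teal.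

6. The forecast names green, with grey 64%, red 42%, green 75% and teal 46%: “Green makes little double at 0 °C and has only 2 min at 40 °C, so it should be best.”

7. The flasks give green highest, with grey 61.7%, red 42.8%, green 78.5% and teal 57.7%. The forecast parts from them on teal, by 12 points.

    substrate + partner ⇌ single product + by-product (K = 0.810, k = 1.50 L mol⁻¹ s⁻¹, Ea = 59.0 kJ mol⁻¹, ΔH = 43.0 kJ mol⁻¹)
    substrate + partner → other mono adduct + by-product (k = 0.220 L mol⁻¹ s⁻¹, Ea = 54.0 kJ mol⁻¹)
    partner + single product → double product + by-product (k = 0.130 L mol⁻¹ s⁻¹, Ea = 46.0 kJ mol⁻¹)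
    partner + other mono adduct → double product + by-product (k = 0.700 L mol⁻¹ s⁻¹, Ea = 52.0 kJ mol⁻¹)
    single product ⇌ isomer of the product (K = 1.60, k = 1.70 × 10⁻⁴ s⁻¹, Ea = 108 kJ mol⁻¹, ΔH = −30.0 kJ mol⁻¹)
    (constants at 40 °C)

8. Green's partner goes from 93.1% of its charge at warming to 53% at the end, a mean of 10.9 mM, so the half-exposure gives 72.8% against 78.5%. Green is not at rest at 6.00 min. By 60.0 min its share is 0.479%, with single product 0.327%, double product 68.1%, substrate 20.8% and partner 1.80% of its charge.

9. The neighbour of red charged with 0.900 equiv of partner ends with 32.4% of it, a mean of 5.96 mM, so the half-exposure gives 59.4%. The computed share there is 64.4%.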